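**Retrosynthetic overview**

- The target is the free phenol of an aryl acrylate. The last step is a mild aminolysis that uncovers the C5–OH next to the ketone.
- The 2,2‑dimethylpyran ring is closed last, at its C3=C4 double bond, by a ring‑rearrangement metathesis. A coumarin that carries a 1,1‑dimethylallyl ether on O5 gives up its own C4 to the new ring, while its lactone ring opens to the acrylate.
- Enabling feature: the temporary pyranone ring of the coumarin (O1–C2(=O)–C3=C4–C4a–C8a). It holds C4 peri to O5, so C4=C3 and the ether vinyl group lie six atoms apart through C4a and C5. Its O1 is the masked phenol oxygen that ends up at C5 of the chromene.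
- The (S)‑carbinol is set before the key step by a catalytic asymmetric Mukaiyama aldol addition of the 8‑acetylcoumarin enol silane to benzaldehyde.
- Ring order: benzene and pyranone rings come with 5,7‑dihydroxycoumarin (C8 acetylation, then chelation‑controlled O5 propargylation and O7 methylation). The pyran ring is formed last as the pyranone ring is cleaved.

Key step: step 7

Assumption: the (R,R)‑bisphosphoramide/SiCl4 system is taken to direct enol silanes to the Re face of aromatic aldehydes, so its (S,S)‑antipode is specified for the Si‑face addition that gives the (S)‑carbinol; if a model run with acetophenone trimethylsilyl enol ether shows the opposite sense, the other catalyst enantiomer is used.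

Assumption: 5,7‑dihydroxycoumarin is treated as a purchased material (it is also the one‑step Pechmann product of phloroglucinol).

**Route**

Step 1
Reactants: 1 5,7‑dihydroxy‑2H‑chromen‑2‑one (5,7‑dihydroxycoumarin); 2 acetyl chloride
Product: 3 8‑acetyl‑5,7‑dihydroxy‑2H‑chromen‑2‑one
Conditions: AlCl3 (4 equiv), PhNO2/ClCH2CH2Cl, 70 °C; then ice/aq. HCl
Reagents that add atoms: acetyl chloride, CC(Cl)=O
Why: Friedel–Crafts C‑acylation, which in 5,7‑dihydroxycoumarins should favour C8 (ortho to the 7‑OH, para to the 5‑OH, the position of highest double‑bond fixation), with the lactone inert to AlCl3.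

Step 2
Reactants: 3 8‑acetyl‑5,7‑dihydroxy‑2H‑chromen‑2‑one; 4 3‑chloro‑3‑methylbut‑1‑yne
Product: 5 8‑acetyl‑7‑hydroxy‑5‑[(2‑methylbut‑3‑yn‑2‑yl)oxy]‑2H‑chromen‑2‑one
Conditions: CuCl2·2H2O (1 mol%), DBU (1.2 equiv), MeCN, 0 °C to rt
Reagents that add atoms: 3‑chloro‑3‑methylbut‑1‑yne, C#CC(C)(C)Cl
Why: copper‑catalysed propargylic etherification of a phenol with a tertiary propargyl chloride, in which the 7‑OH is held in a hydrogen bond to the 8‑acetyl carbonyl so that only the free, more acidic 5‑OH should be alkylated.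

Step 3
Reactants: 5 8‑acetyl‑7‑hydroxy‑5‑[(2‑methylbut‑3‑yn‑2‑yl)oxy]‑2H‑chromen‑2‑one; 6 iodomethane
Product: 7 8‑acetyl‑7‑methoxy‑5‑[(2‑methylbut‑3‑yn‑2‑yl)oxy]‑2H‑chromen‑2‑one
Conditions: MeI (3 equiv), K2CO3, DMF, rt to 40 °C
Reagents that add atoms: iodomethane, CI
Why: Williamson O‑methylation of the remaining chelated phenol, at a temperature far below that of the propargyl ether Claisen cyclisation and under anhydrous carbonate that leaves the lactone closed.

Step 4
Reactants: 7 8‑acetyl‑7‑methoxy‑5‑[(2‑methylbut‑3‑yn‑2‑yl)oxy]‑2H‑chromen‑2‑one; 8 trimethylsilyl trifluoromethanesulfonate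
Product: 9 7‑methoxy‑5‑[(2‑methylbut‑3‑yn‑2‑yl)oxy]‑8‑[1‑(trimethylsilyloxy)ethenyl]‑2H‑chromen‑2‑one
Conditions: TMSOTf (1.3 equiv), Et3N (2 equiv), CH2Cl2, 0 °C; pentane, filtration, concentration (used crude)
Reagents that add atoms: trimethylsilyl trifluoromethanesulfonate, C[Si](C)(C)OS(=O)(=O)C(F)(F)F
Why: soft enolisation and O‑silylation of the only enolisable ketone (silyl enol ether formation), buffered by excess amine so that the tertiary propargyl ether and the lactone are not ionised.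

Step 5
Reactants: 9 7‑methoxy‑5‑[(2‑methylbut‑3‑yn‑2‑yl)oxy]‑8‑[1‑(trimethylsilyloxy)ethenyl]‑2H‑chromen‑2‑one; 10 benzaldehyde
Product: 12 8‑[(3S)‑3‑hydroxy‑3‑phenylpropanoyl]‑7‑methoxy‑5‑[(2‑methylbut‑3‑yn‑2‑yl)oxy]‑2H‑chromen‑2‑one, via trichlorosilyl aldolate 11 (not isolated)
Conditions: SiCl4 (1.5 equiv), (S,S)‑bisphosphoramide (pentane‑1,5‑diyl‑linked bis‑phosphoramide built from (S)‑N,N'‑dimethyl‑1,1'‑binaphthyl‑2,2'‑diamine, 5 mol%), iPr2NEt (10 mol%), CH2Cl2, −78 °C; then sat. aq. NaHCO3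
Reagents that add atoms: benzaldehyde, O=Cc1ccccc1; silicon tetrachloride, Cl[Si](Cl)(Cl)Cl (its atoms are held only by intermediate 11)
Why: Lewis‑base‑catalysed, SiCl4‑mediated asymmetric Mukaiyama aldol addition, in which the chiral phosphoramide‑bound trichlorosilyl cation activates benzaldehyde and exposes its Si face to the enol silane, so that the catalyst alone sets the (S)‑carbinol centre while alkyne, lactone and tertiary ether stay inert at −78 °C.

Step 6
Reactants: 12 8‑[(3S)‑3‑hydroxy‑3‑phenylpropanoyl]‑7‑methoxy‑5‑[(2‑methylbut‑3‑yn‑2‑yl)oxy]‑2H‑chromen‑2‑one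
Product: 13 8‑[(3S)‑3‑hydroxy‑3‑phenylpropanoyl]‑7‑methoxy‑5‑[(2‑methylbut‑3‑en‑2‑yl)oxy]‑2H‑chromen‑2‑one
Conditions: H2 (1 atm), Pd/CaCO3 poisoned with Pb(OAc)2, quinoline, EtOAc, rt, stopped after 1 equiv H2
Reagents that add atoms: none
Why: Lindlar semihydrogenation of the terminal alkyne to the 1,1‑dimethylallyl ether, which should leave the conjugated lactone alkene, the aryl ketone and the benzylic alcohol untouched and is run at rt so the Claisen‑prone ether is not heated.

Step 7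
Reactants: 13 8‑[(3S)‑3‑hydroxy‑3‑phenylpropanoyl]‑7‑methoxy‑5‑[(2‑methylbut‑3‑en‑2‑yl)oxy]‑2H‑chromen‑2‑one
Product: 14 6‑[(3S)‑3‑hydroxy‑3‑phenylpropanoyl]‑7‑methoxy‑2,2‑dimethyl‑2H‑chromen‑5‑yl prop‑2‑enoate
Conditions: RuCl2(H2IMes)(=CH‑C6H4‑2‑OiPr) (second‑generation Hoveyda–Grubbs catalyst, H2IMes = 1,3‑dimesitylimidazolidin‑2‑ylidene, 5–10 mol%), toluene (0.01 M), 40 °C
Reagents that add atoms: none
Why: Proposed new method: a ring‑rearrangement metathesis in which the internal olefin is the C3=C4 alkene of an unstrained benzo‑fused lactone; the ruthenium carbene loads on the vinyl group of the ether and closes onto coumarin C4, forming the chromene C3=C4 bond and leaving an ester‑substituted carbene on the former C3 that passes on to the vinyl group of the next substrate molecule, while the methylidene RuCl2(H2IMes)(=CH2) can reach the same product by opening the lactone alkene first (the reverse of the known coumarin‑forming RCM of 2‑vinylaryl acrylates) and closing the resulting benzylidene onto the vinyl group. The closest known reactions are the RCM of 2‑vinylaryl 1,1‑dimethylallyl ethers to 2,2‑dimethyl‑2H‑chromenes and the ring‑opening/ring‑closing metathesis of cycloalkenes that carry a tethered olefin. The pyran ring closes in a six‑membered ring‑closing‑metathesis mode (C4, C4a, C5, O, CMe2, CH), the cis alkene is dictated by the ring, and no stereocentre is formed or touched. The step is a net isomerisation that should run downhill: the lactone gives up its enforced s‑cis ester geometry on becoming an open acrylate, the gem‑dimethyl group favours the pyran ring and shields the new alkene from re‑opening, and the hindered aryl acrylate is a poor partner for the back reaction. The selectivity needed is metathesis ahead of the thermal Claisen shift of the 1,1‑dimethylallyl aryl ether to C6, secured by working at 40 °C, and closure at C4 only, secured because every other closure would give a ring of eight or more members; the free alcohol and ketone are tolerated by the ruthenium carbene.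

Step 8
Reactants: 14 6‑[(3S)‑3‑hydroxy‑3‑phenylpropanoyl]‑7‑methoxy‑2,2‑dimethyl‑2H‑chromen‑5‑yl prop‑2‑enoate
Product: 15 (3S)‑3‑hydroxy‑1‑(5‑hydroxy‑7‑methoxy‑2,2‑dimethyl‑2H‑chromen‑6‑yl)‑3‑phenylpropan‑1‑one
Conditions: morpholine (3 equiv), THF, 0 °C to rt; pH 5 citrate buffer work‑up
Reagents that add atoms: none
Why: aza‑Michael addition of morpholine to the aryl acrylate followed by aminolysis of the activated ortho‑acyl aryl ester should free the phenol without hydroxide or alkoxide, so that retro‑aldol cleavage and dehydration of the β‑hydroxy ketone to the chalcone or flavanone are avoided.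

**Compound list**

1 | 5,7‑dihydroxy‑2H‑chromen‑2‑one | O=C1C=Cc2c(O)cc(O)cc2O1 | starting material
2 | acetyl chloride | CC(Cl)=O | starting material
3 | 8‑acetyl‑5,7‑dihydroxy‑2H‑chromen‑2‑one | CC(=O)c1c(O)cc(O)c2C=CC(=O)Oc12 | intermediate
4 | 3‑chloro‑3‑methylbut‑1‑yne | C#CC(C)(C)Cl | starting material
5 | 8‑acetyl‑7‑hydroxy‑5‑[(2‑methylbut‑3‑yn‑2‑yl)oxy]‑2H‑chromen‑2‑one | CC(=O)c1c(O)cc(OC(C)(C)C#C)c2C=CC(=O)Oc12 | intermediate
6 | iodomethane | CI | starting material
7 | 8‑acetyl‑7‑methoxy‑5‑[(2‑methylbut‑3‑yn‑2‑yl)oxy]‑2H‑chromen‑2‑one | CC(=O)c1c(OC)cc(OC(C)(C)C#C)c2C=CC(=O)Oc12 | intermediate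
8 | trimethylsilyl trifluoromethanesulfonate | C[Si](C)(C)OS(=O)(=O)C(F)(F)F | starting material
9 | 7‑methoxy‑5‑[(2‑methylbut‑3‑yn‑2‑yl)oxy]‑8‑[1‑(trimethylsilyloxy)ethenyl]‑2H‑chromen‑2‑one | C=C(O[Si](C)(C)C)c1c(OC)cc(OC(C)(C)C#C)c2C=CC(=O)Oc12 | intermediate
10 | benzaldehyde | O=Cc1ccccc1 | starting material
11 | 7‑methoxy‑5‑[(2‑methylbut‑3‑yn‑2‑yl)oxy]‑8‑[(3S)‑3‑phenyl‑3‑(trichlorosilyloxy)propanoyl]‑2H‑chromen‑2‑one | O=C(C[C@H](O[Si](Cl)(Cl)Cl)c1ccccc1)c1c(OC)cc(OC(C)(C)C#C)c2C=CC(=O)Oc12 | intermediate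
12 | 8‑[(3S)‑3‑hydroxy‑3‑phenylpropanoyl]‑7‑methoxy‑5‑[(2‑methylbut‑3‑yn‑2‑yl)oxy]‑2H‑chromen‑2‑one | O=C(C[C@H](O)c1ccccc1)c1c(OC)cc(OC(C)(C)C#C)c2C=CC(=O)Oc12 | intermediate
13 | 8‑[(3S)‑3‑hydroxy‑3‑phenylpropanoyl]‑7‑methoxy‑5‑[(2‑methylbut‑3‑en‑2‑yl)oxy]‑2H‑chromen‑2‑one | O=C(C[C@H](O)c1ccccc1)c1c(OC)cc(OC(C)(C)C=C)c2C=CC(=O)Oc12 | intermediate
14 | 6‑[(3S)‑3‑hydroxy‑3‑phenylpropanoyl]‑7‑methoxy‑2,2‑dimethyl‑2H‑chromen‑5‑yl prop‑2‑enoate | C=CC(=O)Oc1c(C(=O)C[C@H](O)c2ccccc2)c(OC)cc2OC(C)(C)C=Cc12 | intermediate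
15 | (3S)‑3‑hydroxy‑1‑(5‑hydroxy‑7‑methoxy‑2,2‑dimethyl‑2H‑chromen‑6‑yl)‑3‑phenylpropan‑1‑one | COc1cc2c(c(O)c1C(=O)C[C@H](O)c1ccccc1)C=CC(C)(C)O2 | target

**Step count and risks**

Total step count: 8. Longest linear sequence: 8 steps.

Steps most likely to fail:

1. Step 7 (Proposed new method). The carbene may fail to engage the electron‑poor lactone alkene, so that no ring opening occurs, or the 1,1‑dimethylallyl ether may undergo Claisen rearrangement or the catalyst may decompose before turnover. The fallback uses known chemistry, sets out from 12 (before the semihydrogenation, when the lactone C3=C4 is the only alkene) and comes back at 15. The lactone alkene of 12 is cleaved by dihydroxylation and periodate (OsO4 cat., NMO, acetone/H2O; then NaIO4), and the aryl glyoxylate so formed is hydrolysed on bicarbonate work‑up to 2‑hydroxy‑3‑[(3S)‑3‑hydroxy‑3‑phenylpropanoyl]‑4‑methoxy‑6‑[(2‑methylbut‑3‑yn‑2‑yl)oxy]benzaldehyde F1. Wittig methylenation (Ph3PCH3Br/KN(SiMe3)2 in excess, THF, −78 to 0 °C) should give (3S)‑1‑{3‑ethenyl‑2‑hydroxy‑6‑methoxy‑4‑[(2‑methylbut‑3‑yn‑2‑yl)oxy]phenyl}‑3‑hydroxy‑3‑phenylpropan‑1‑one F2. Lindlar semihydrogenation of the alkyne then gives (3S)‑1‑{3‑ethenyl‑2‑hydroxy‑6‑methoxy‑4‑[(2‑methylbut‑3‑en‑2‑yl)oxy]phenyl}‑3‑hydroxy‑3‑phenylpropan‑1‑one F3. Conventional RCM of the styrene with the allyl ether (RuCl2(H2IMes)(PCy3)(=CHPh), second‑generation Grubbs catalyst, CH2Cl2, 40 °C) closes the same C3=C4 bond with loss of ethylene and gives 15 directly.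

2. Step 5. The hindered, twisted enol silane may add with poor facial selectivity or too slowly, or the Lewis acid may ionise the tertiary propargyl ether. The fallback sets out from 7 and comes back at 12. Claisen–Schmidt condensation of 7 with benzaldehyde (piperidine or Ba(OH)2, EtOH) gives 7‑methoxy‑5‑[(2‑methylbut‑3‑yn‑2‑yl)oxy]‑8‑[(2E)‑3‑phenylprop‑2‑enoyl]‑2H‑chromen‑2‑one F4. Juliá–Colonna nucleophilic epoxidation (poly‑D‑leucine, urea–H2O2, DBU, THF; the L‑polymer is the one expected to give the (2R,3S) series) should give 7‑methoxy‑5‑[(2‑methylbut‑3‑yn‑2‑yl)oxy]‑8‑{[(2S,3R)‑3‑phenyloxiran‑2‑yl]carbonyl}‑2H‑chromen‑2‑one F5. Reductive cleavage of the Cα–O bond of the epoxy ketone (PhSeSePh/NaBH4/AcOH, EtOH, 0 °C) keeps the C3–O bond, so the (3R) epoxide carbon becomes the (3S) carbinol of 12 by a change of CIP priorities only.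

3. Step 1. Acylation may occur at C6 or at both C6 and C8, giving a regioisomer mixture. The fallback sets out from 1 and comes back at 3. Selective acetylation of the more acidic 7‑OH (Ac2O 1 equiv, pyridine, 0 °C) gives 5‑hydroxy‑2‑oxo‑2H‑chromen‑7‑yl acetate F6, and Fries rearrangement (AlCl3, PhNO2, 120 °C) should deliver the acyl group from O7 to the adjacent C8, as 7‑acyloxycoumarins are known to do, giving 3.

**Further compounds**

F1 | step 7 | 2‑hydroxy‑3‑[(3S)‑3‑hydroxy‑3‑phenylpropanoyl]‑4‑methoxy‑6‑[(2‑methylbut‑3‑yn‑2‑yl)oxy]benzaldehyde | O=Cc1c(O)c(C(=O)C[C@H](O)c2ccccc2)c(OC)cc1OC(C)(C)C#C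
F2 | step 7 | (3S)‑1‑{3‑ethenyl‑2‑hydroxy‑6‑methoxy‑4‑[(2‑methylbut‑3‑yn‑2‑yl)oxy]phenyl}‑3‑hydroxy‑3‑phenylpropan‑1‑one | C=Cc1c(O)c(C(=O)C[C@H](O)c2ccccc2)c(OC)cc1OC(C)(C)C#C
F3 | step 7 | (3S)‑1‑{3‑ethenyl‑2‑hydroxy‑6‑methoxy‑4‑[(2‑methylbut‑3‑en‑2‑yl)oxy]phenyl}‑3‑hydroxy‑3‑phenylpropan‑1‑one | C=Cc1c(O)c(C(=O)C[C@H](O)c2ccccc2)c(OC)cc1OC(C)(C)C=C
F4 | step 5 | 7‑methoxy‑5‑[(2‑methylbut‑3‑yn‑2‑yl)oxy]‑8‑[(2E)‑3‑phenylprop‑2‑enoyl]‑2H‑chromen‑2‑one | O=C(/C=C/c1ccccc1)c1c(OC)cc(OC(C)(C)C#C)c2C=CC(=O)Oc12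
F5 | step 5 | 7‑methoxy‑5‑[(2‑methylbut‑3‑yn‑2‑yl)oxy]‑8‑{[(2S,3R)‑3‑phenyloxiran‑2‑yl]carbonyl}‑2H‑chromen‑2‑one | O=C([C@H]1O[C@@H]1c1ccccc1)c1c(OC)cc(OC(C)(C)C#C)c2C=CC(=O)Oc12
F6 | step 1 | 5‑hydroxy‑2‑oxo‑2H‑chromen‑7‑yl acetate | CC(=O)Oc1cc(O)c2C=CC(=O)Oc2c1
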